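The cyclohexane ring (ring B: carbinol C1', CH2 C2', CH2 C3', CMeCl C4', CHBr C5', CH2 C6') hides a 1-substituted 4-methylcyclohexa-1,4-diene: the C4'/C5' bromochloride is a masked alkene, the C1' carbinol a hydrated C1'=C2' bond, and C1' and C4' are para. The key step is therefore a cobalt-catalysed [4+2] cycloaddition of isoprene with a terminal alkyne carried by the cyclopentane (ring A), forming C2'–C3' and C1'–C6' at once. The alkyne comes from (−)-camphor, whose CH2–CH2 bridge becomes C2'–C1' by a radical ring fragmentation that also installs the ring A bromide. C1', C4' and C5' are then relayed from ring A by directed epoxidation and transannular bromoetherification.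

Key step: step 6

Remark (numbering): ring A is C1 (quaternary, methyl), C2 (CMe2), C3 (CHBr), C4 (CH2), C5 (CHOH); "bornane C n" refers to camphor numbering in steps 1 to 4.
Remark (assumption): (1S)-(−)-camphor is taken as the commercial enantiomer; its C1 and C4 map onto C1 and C3 of the target.

Step 1
Reactants: 1 (1S,4S)-camphor
Product: 3 (1S,2S,4S)-isobornyl acetate (2-exo-acetoxybornane), via lithium isoborneolate 2 (not isolated)
Conditions: L-Selectride (LiBH(s-Bu)3), THF, −78 °C; then Ac2O, DMAP (cat.), −78 °C to rt
Reagents that add atoms: acetic anhydride, CC(=O)OC(C)=O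
Why: Hydride reduction of the ketone from the endo face (the exo face is shielded by the syn C7 methyl) should give the exo alkoxide, which is O-acetylated in the same flask.

Step 2
Reactants: 3 (1S,2S,4S)-isobornyl acetate
Product: 4 5-oxoisobornyl acetate (2-exo-acetoxybornan-5-one)
Conditions: CrO3, AcOH/Ac2O, 40 °C
Reagents that add atoms: chromium trioxide, O=[Cr](=O)=O
Why: Remote methylene oxidation by hexavalent chromium, in which the acetoxy group deactivates bornane C2, C3 and C6 inductively so that the most distant methylene, bornane C5, should be oxidised to the ketone without touching a stereocentre.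

Step 3
Reactants: 4 5-oxoisobornyl acetate
Product: 5 5-exo-hydroxyisobornyl acetate (2-exo-acetoxy-5-exo-hydroxybornane)
Conditions: NaBH4, MeOH, 0 °C
Reagents that add atoms: none
Why: Borohydride reduction of the ketone in the presence of the ester should give mainly the 5-exo alcohol by endo attack, and its configuration is immaterial because this carbon becomes the aldehyde carbon in step 4.

Step 4
Reactants: 5 5-exo-hydroxyisobornyl acetate
Product: 7 2-[(1S,3S,5S)-5-acetoxy-3-bromo-1,2,2-trimethylcyclopentyl]acetaldehyde, via 5-exo-hypobromite 6 (not isolated)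
Conditions: HgO, Br2, benzene, rt, visible light
Reagents that add atoms: bromine, BrBr
Why: Alkoxy-radical β-fragmentation (hypobromite photolysis): O–Br homolysis gives the alkoxy radical, strain-releasing scission of the bornane C4–C5 bond gives the aldehyde and a secondary cyclopentyl radical, and bromine-atom transfer to that radical should occur on the face opposite to the exo-acetoxy group and the C1 methyl group, placing Br at C3 cis to the CH2CHO chain.

Step 5
Reactants: 7 2-[(1S,3S,5S)-5-acetoxy-3-bromo-1,2,2-trimethylcyclopentyl]acetaldehyde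
Product: 9 (1S,2S,4S)-4-bromo-2-ethynyl-2,3,3-trimethylcyclopentyl acetate, via enol triflate 8 (not isolated)
Conditions: Tf2O, 2,6-di-tert-butyl-4-methylpyridine, CH2Cl2, 0 °C to rt; then KOt-Bu, THF, −40 °C
Reagents that add atoms: none
Why: O-Triflation of the aldehyde enol followed by base-induced elimination of triflic acid (β-elimination, or α-elimination and 1,2-hydrogen shift of the alkylidene carbene) should give the terminal alkyne with unchanged carbon count, while the neopentyl-type secondary bromide and the acetate should survive the brief exposure to hindered base at low temperature.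

Step 6
Reactants: 9 (1S,2S,4S)-4-bromo-2-ethynyl-2,3,3-trimethylcyclopentyl acetate; 10 isoprene (2-methylbuta-1,3-diene)
Product: 11 (1S,2S,4S)-4-bromo-2,3,3-trimethyl-2-(4-methylcyclohexa-1,4-dien-1-yl)cyclopentyl acetate
Conditions: CoBr2(dppe) (10 mol %), ZnI2 (20 mol %), Zn powder (20 mol %), isoprene (3 equiv), CH2Cl2, rt
Reagents that add atoms: none
Why: Low-valent (formally monovalent) cobalt, generated from CoBr2(dppe) by zinc, binds the alkyne and the s-cis diene, oxidative cyclisation gives a cobaltacycle and reductive elimination releases the cyclohexa-1,4-diene, so that the C2'–C3' and C1'–C6' bonds form in one catalytic event. The closest known reaction type is the cobalt-catalysed neutral Diels–Alder reaction of unactivated terminal alkynes with 2-substituted 1,3-dienes. Ring B closes in an intermolecular [4+2] mode, four carbons coming from isoprene and two (C1', C2') from the alkyne. No stereocentre is created, since C1' stays trigonal and is made stereogenic in steps 10 and 11 under control of ring A. The step needs the 1,4 (para) orientation of the cyclopentyl and methyl groups and tolerance of the secondary bromide; the dppe ligand is known to give the 1,4-pattern with terminal alkynes, the bulky quaternary propargylic carbon reinforces it, and the neopentyl-type C–Br bond should be slow to react with the cobalt catalyst at room temperature.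

Step 7
Reactants: 11 (1S,2S,4S)-4-bromo-2,3,3-trimethyl-2-(4-methylcyclohexa-1,4-dien-1-yl)cyclopentyl acetate
Product: 12 (1S,2S,4S)-4-bromo-2,3,3-trimethyl-2-(4-methylcyclohexa-1,4-dien-1-yl)cyclopentan-1-ol
Conditions: K2CO3 (cat.), MeOH, rt
Reagents that add atoms: none
Why: Base-catalysed transesterification removes the acetate, whose face-blocking role ended in step 4, without affecting the hindered bromide or the skipped diene.

Step 8
Reactants: 12 (1S,2S,4S)-4-bromo-2,3,3-trimethyl-2-(4-methylcyclohexa-1,4-dien-1-yl)cyclopentan-1-ol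
Product: 13 (2S,4S)-4-bromo-2,3,3-trimethyl-2-(4-methylcyclohexa-1,4-dien-1-yl)cyclopentan-1-one
Conditions: Dess–Martin periodinane, NaHCO3, CH2Cl2, 0 °C
Reagents that add atoms: none
Why: Dess–Martin oxidation under buffered, non-basic conditions should give the β-bromo ketone without loss of HBr, and the quaternary C1 excludes both epimerisation and conjugation of the C1'=C2' bond.

Step 9
Reactants: 13 (2S,4S)-4-bromo-2,3,3-trimethyl-2-(4-methylcyclohexa-1,4-dien-1-yl)cyclopentan-1-one
Product: 14 (1R,2S,4S)-4-bromo-2,3,3-trimethyl-2-(4-methylcyclohexa-1,4-dien-1-yl)cyclopentan-1-ol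
Conditions: NaBH4, CeCl3·7H2O, MeOH, −78 °C
Reagents that add atoms: none
Why: Luche reduction, in which hydride should add to the C5 carbonyl from the face of the C1 methyl group, anti to the bulky cyclohexadienyl group and the cis C3 bromide, so that the hydroxyl ends up cis to both (net inversion at C5 over steps 8 and 9) under conditions mild enough for a β-bromo ketone.

Step 10
Reactants: 14 (1R,2S,4S)-4-bromo-2,3,3-trimethyl-2-(4-methylcyclohexa-1,4-dien-1-yl)cyclopentan-1-ol
Product: 15 the C1'–C2' epoxide of 14 (4-methyl-7-oxabicyclo[4.1.0]hept-3-en-1-yl group on C1, epoxide oxygen on the face turned towards the C5 hydroxyl, C1' configured as in the target)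
Conditions: VO(acac)2 (5 mol %), t-BuOOH, CH2Cl2, 0 °C
Reagents that add atoms: tert-butyl hydroperoxide, CC(C)(C)OO
Why: Hydroxyl-directed (homoallylic) vanadium-catalysed epoxidation delivers oxygen only to the proximal C1'=C2' bond, and in the reactive rotamer the small vinylic C2'–H side should lie next to the gem-dimethyl carbon C2 and the C6' methylene next to the C1 methyl group (least allylic strain), which fixes the C1' configuration of the target.

Step 11
Reactants: 15 the C1'–C2' epoxide of 14
Product: 16 (1R,2S,4S)-4-bromo-2-[(1R)-1-hydroxy-4-methylcyclohex-3-en-1-yl]-2,3,3-trimethylcyclopentan-1-ol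
Conditions: LiAlH4, THF, 0 °C to rt
Reagents that add atoms: none
Why: SN2 hydride opening of the trisubstituted epoxide at its less substituted carbon C2' should leave the oxygen on C1' with retention and give the tertiary alcohol, the neopentyl-type secondary bromide being inert to SN2 attack by hydride.

Step 12
Reactants: 16 (1R,2S,4S)-4-bromo-2-[(1R)-1-hydroxy-4-methylcyclohex-3-en-1-yl]-2,3,3-trimethylcyclopentan-1-ol
Product: 17 4-bromo-2-(2-endo-bromo-1-methyl-7-oxabicyclo[2.2.1]heptan-4-yl)-2,3,3-trimethylcyclopentan-1-ol (ring A as in 16; oxygen bridge C1'–O–C4', C5' bromide anti to the bridge)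
Conditions: NBS, CH2Cl2, 0 °C
Reagents that add atoms: N-bromosuccinimide, O=C1CCC(=O)N1Br
Why: Transannular bromoetherification, in which only the bromonium ion on the face anti to the C1' hydroxyl can be captured by that oxygen at the tertiary carbon C4' (Markovnikov, anti addition, 5-exo), sets the C5' bromide trans to the oxygen bridge and puts the C4' oxygen on the face later needed for chlorine.

Step 13
Reactants: 17 4-bromo-2-(2-endo-bromo-1-methyl-7-oxabicyclo[2.2.1]heptan-4-yl)-2,3,3-trimethylcyclopentan-1-ol
Product: 18 (1R,3S,4S)-3-bromo-1-[(1S,3S,5R)-3-bromo-5-hydroxy-1,2,2-trimethylcyclopentyl]-4-chloro-4-methylcyclohexan-1-ol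
Conditions: TiCl4, CH2Cl2, −78 to −30 °C; then aq. NaHCO3
Reagents that add atoms: titanium tetrachloride, Cl[Ti](Cl)(Cl)Cl
Why: Lewis-acid cleavage of a tertiary ether to a tertiary chloride, in which TiCl4 chelated between the C5 oxygen and the bridging oxygen ionises the C4'–O bond with anchimeric help from the anti-periplanar C5' bromine and chloride opens the resulting bromonium ion at the tertiary C4' on the face just vacated by oxygen, so that C4' is substituted with net retention and the trans-bromochloride of the target should result.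

Compound list
1 | (1S,4S)-camphor, (−)-camphor | CC1(C)[C@@H]2CC(=O)[C@@]1(C)CC2 | starting material
2 | lithium (1S,2S,4S)-isoborneolate (exo alkoxide) | [Li+].CC1(C)[C@@H]2C[C@H]([O-])[C@@]1(C)CC2 | intermediate
3 | (1S,2S,4S)-isobornyl acetate (2-exo-acetoxybornane) | CC1(C)[C@@H]2C[C@H](OC(C)=O)[C@@]1(C)CC2 | intermediate
4 | 5-oxoisobornyl acetate (2-exo-acetoxybornan-5-one, bridgeheads as in 1) | CC1(C)[C@@H]2C[C@H](OC(C)=O)[C@@]1(C)CC2=O | intermediate
5 | 5-exo-hydroxyisobornyl acetate (2-exo-acetoxy-5-exo-hydroxybornane) | CC1(C)[C@@H]2C[C@H](OC(C)=O)[C@@]1(C)C[C@@H]2O | intermediate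
6 | 5-exo-hypobromite of 5 | CC1(C)[C@@H]2C[C@H](OC(C)=O)[C@@]1(C)C[C@@H]2OBr | intermediate
7 | 2-[(1S,3S,5S)-5-acetoxy-3-bromo-1,2,2-trimethylcyclopentyl]acetaldehyde (Br cis, OAc trans to the CH2CHO chain) | CC1(C)[C@@H](Br)C[C@H](OC(C)=O)[C@@]1(C)CC=O | intermediate
8 | enol triflate of 7 (1-alkenyl triflate, E/Z mixture) | CC1(C)[C@@H](Br)C[C@H](OC(C)=O)[C@@]1(C)C=COS(=O)(=O)C(F)(F)F | intermediate
9 | (1S,2S,4S)-4-bromo-2-ethynyl-2,3,3-trimethylcyclopentyl acetate | CC1(C)[C@@H](Br)C[C@H](OC(C)=O)[C@@]1(C)C#C | intermediate
10 | isoprene | C=CC(C)=C | starting material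
11 | (1S,2S,4S)-4-bromo-2,3,3-trimethyl-2-(4-methylcyclohexa-1,4-dien-1-yl)cyclopentyl acetate | CC1(C)[C@@H](Br)C[C@H](OC(C)=O)[C@@]1(C)C1=CCC(C)=CC1 | intermediate
12 | (1S,2S,4S)-4-bromo-2,3,3-trimethyl-2-(4-methylcyclohexa-1,4-dien-1-yl)cyclopentan-1-ol (OH trans to the dienyl group) | CC1(C)[C@@H](Br)C[C@H](O)[C@@]1(C)C1=CCC(C)=CC1 | intermediate
13 | (2S,4S)-4-bromo-2,3,3-trimethyl-2-(4-methylcyclohexa-1,4-dien-1-yl)cyclopentan-1-one | CC1(C)[C@@H](Br)CC(=O)[C@@]1(C)C1=CCC(C)=CC1 | intermediate
14 | (1R,2S,4S)-4-bromo-2,3,3-trimethyl-2-(4-methylcyclohexa-1,4-dien-1-yl)cyclopentan-1-ol (OH, Br and dienyl group all cis) | CC1(C)[C@@H](Br)C[C@@H](O)[C@@]1(C)C1=CCC(C)=CC1 | intermediate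
15 | C1'–C2' epoxide of 14 (oxygen on the face towards the C5 hydroxyl) | CC1(C)[C@@H](Br)C[C@@H](O)[C@@]1(C)[C@@]23O[C@@H]2CC(C)=CC3 | intermediate
16 | (1R,2S,4S)-4-bromo-2-[(1R)-1-hydroxy-4-methylcyclohex-3-en-1-yl]-2,3,3-trimethylcyclopentan-1-ol | CC1(C)[C@@H](Br)C[C@@H](O)[C@@]1(C)[C@@]1(O)CCC(C)=CC1 | intermediate
17 | 4-bromo-2-(2-endo-bromo-1-methyl-7-oxabicyclo[2.2.1]heptan-4-yl)-2,3,3-trimethylcyclopentan-1-ol | CC1(C)[C@@H](Br)C[C@@H](O)[C@@]1(C)[C@]12CC[C@](C)(O1)[C@@H](Br)C2 | intermediate
18 | (1R,3S,4S)-3-bromo-1-[(1S,3S,5R)-3-bromo-5-hydroxy-1,2,2-trimethylcyclopentyl]-4-chloro-4-methylcyclohexan-1-ol | CC1(C)[C@@H](Br)C[C@@H](O)[C@@]1(C)[C@@]1(O)CC[C@](C)(Cl)[C@@H](Br)C1 | target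

Total step count: 13
Longest linear sequence: 13 steps, from (1S,4S)-camphor

Steps most likely to fail

Step 13. The ether may ionise at the wrong bridgehead (C1'), chloride may enter at the secondary C5', or the bromonium ion may lose a proton. In that case the ether stage would be bypassed. Diol 16 would be treated with NBS and ClTi(Oi-Pr)3 (CH2Cl2/hexane, −20 °C), a titanium-alkoxide-directed bromochlorination of the alkene: the C1' titanium alkoxide hands chloride to C4' across the ring on its own face while the bromonium ion sits on the opposite face. This fallback sets out from 16, comes back at 18 and makes no new compound.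

Step 4. Bromine-atom transfer to the planar C3 radical may show poor facial selectivity, and 1,5-hydrogen transfer within the alkoxy radical may compete with fragmentation. If C3 epimers result, the mixture would be carried through steps 5 to 8 and converged at ketone 13 by polar chemistry. DBU (CH2Cl2, 0 °C) should eliminate HBr from both epimers to the single enone 4,4,5-trimethyl-5-(4-methylcyclohexa-1,4-dien-1-yl)cyclopent-2-en-1-one F1 (quaternary centre as in 13). Reversible conjugate addition of Me3SiBr (CH2Cl2, −78 to 0 °C, trace 2,6-lutidine) should give the β-bromo trimethylsilyl enol ether F2, with bromine pseudo-equatorial and cis to the large C1 substituent under thermodynamic control. Mild aqueous work-up then returns 13 as the cis epimer. This fallback sets out from 13 and comes back at 13.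

Step 10. Rotamer control at C1' may be weak, giving the wrong face, and the skipped diene may be oxidised towards the arene. A chair-like iodocarbonate cyclisation would replace the epoxide route. Alcohol 14 would be converted with Boc2O/DMAP into the tert-butyl carbonate F3. IBr (toluene, −78 °C) should then close the six-membered cyclic carbonate of the C5/C1' diol bearing iodine at C2', F4, by anti addition with oxygen at the tertiary C1'. Bu3SnH/Et3B (−20 °C) should remove the iodide in preference to the hindered bromide to give the cyclic carbonate F5, and K2CO3/MeOH would release diol 16. This fallback sets out from 14 and comes back at 16, which also avoids LiAlH4.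

Further compounds
F1 | step 4 | 4,4,5-trimethyl-5-(4-methylcyclohexa-1,4-dien-1-yl)cyclopent-2-en-1-one (quaternary centre as in 13) | CC1(C)C=CC(=O)[C@@]1(C)C1=CCC(C)=CC1
F2 | step 4 | 3-bromo-4,4,5-trimethyl-5-(4-methylcyclohexa-1,4-dien-1-yl)cyclopent-1-enyl trimethylsilyl ether (Br cis to the dienyl group) | CC1(C)[C@@H](Br)C=C(O[Si](C)(C)C)[C@@]1(C)C1=CCC(C)=CC1
F3 | step 10 | tert-butyl carbonate of 14 | CC1(C)[C@@H](Br)C[C@@H](OC(=O)OC(C)(C)C)[C@@]1(C)C1=CCC(C)=CC1
F4 | step 10 | cyclic carbonate of the C5/C1' diol with iodine at C2' (iodine trans to the C1' oxygen) | CC1(C)[C@@H](Br)C[C@H]2OC(=O)O[C@]3(CC=C(C)C[C@@H]3I)[C@@]12C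
F5 | step 10 | cyclic carbonate of diol 16 | CC1(C)[C@@H](Br)C[C@H]2OC(=O)O[C@]3(CC=C(C)CC3)[C@@]12C
F0 | step 13 | none | none
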